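## Retrosynthetic overview

1. The target is a 7-O-alkylated 8-methoxycoumarin whose side chain ends in a (5R)-3-methylfuran-2(5H)-one (ring atoms O1, C2(=O), C3(Me), C4H, C5H). The α-methylene ketone comes last, by oxidation of an allylic alcohol made by Nozaki–Hiyama–Kishi union of a 2-bromoallyl butenolide with the aryloxyacetaldehyde derived from 7-hydroxy-8-methoxycoumarin.
2. The butenolide is cut across C3=C4 and O1–C5 into a terminal alkyne (2-bromopent-1-en-4-yne) and tert-butyl 2-diazopropanoate. Both bonds form in one flask: copper-catalysed asymmetric alkyne–carbene coupling to an axially chiral allenoate, then gold-triggered lactonisation with axis-to-centre chirality transfer.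
3. Enabling feature: C3 carries both the methyl group and the carboxyl carbon C2, so it is a carboxy(methyl)carbene, available as a diazo ester. C4 is an unsubstituted CH and C5 holds one H, so C4–C5–H is the C≡C–H of a terminal alkyne, and the ring is an isomer of a 2-methyl-2,3-allenoate.
4. Polarity is reversed on both carbons: C3 (normally an enolate carbon) reacts as an electrophilic carbene and C4 (normally the electrophilic β-carbon) as a nucleophilic acetylide.
5. Ring order: the coumarin bicycle is bought intact; the butenolide is the only ring built (step 5); no protecting groups are used.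

Key step: step 5

Assumption: 7-hydroxy-8-methoxycoumarin and L-alanine tert-butyl ester (liberated from its hydrochloride with aq. NaHCO3 before use) are taken as purchasable.
Assumption: the carbinol carbon created in step 6 is carried as both epimers, because step 7 removes it.
Assumption: the sense of induction of the copper catalyst in step 5 cannot be predicted with confidence; the ligand antipode that gives the (aR)-allenoate is to be fixed in a model run.

## Route

Step 1
Reactants: 1 7-hydroxy-8-methoxy-2H-chromen-2-one; 2 2-bromo-1,1-diethoxyethane
Product: 3 7-(2,2-diethoxyethoxy)-8-methoxy-2H-chromen-2-one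
Conditions: K2CO3 (1.5 equiv), KI (10 mol %), DMF, 100 °C
Reagents that add atoms: none
Why: Williamson ether synthesis on the acidic 7-OH; the coumarin lactone tolerates carbonate in dry DMF and no stereocenter is formed.

Step 2
Reactants: 3 7-(2,2-diethoxyethoxy)-8-methoxy-2H-chromen-2-one
Product: 4 2-[(8-methoxy-2-oxo-2H-chromen-7-yl)oxy]acetaldehyde
Conditions: 2 M aq. HCl/THF (1:2), 50 °C; used crude
Reagents that add atoms: water, O
Why: acid-catalysed acetal hydrolysis in dilute aqueous acid, far below the forcing anhydrous conditions that would cyclise the aryloxyacetaldehyde onto C6 to a furocoumarin.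

Step 3
Reactants: 5 2,3-dibromoprop-1-ene; 6 ethynylmagnesium bromide
Product: 7 2-bromopent-1-en-4-yne
Conditions: CuCl (5 mol %), THF, 0 °C to rt; distilled and kept as a stock solution
Reagents that add atoms: none
Why: copper-catalysed allylic substitution of the allylic bromide by the alkynyl Grignard reagent; SN2 and SN2' attack give the same 2-bromoallyl product and the vinylic bromide is inert.

Step 4
Reactants: 8 L-alanine tert-butyl ester
Product: 9 tert-butyl 2-diazopropanoate
Conditions: isoamyl nitrite (1.2 equiv), AcOH (10 mol %), CHCl3, reflux, short reaction time; used as a solution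
Reagents that add atoms: isoamyl nitrite, CC(C)CCON=O
Why: diazotisation of an α-amino ester with an alkyl nitrite under catalytic acid, the diazonium ion losing its α-proton to give the stabilised diazo ester; the alanine stereocenter is erased on purpose.

Step 5
Reactants: 7 2-bromopent-1-en-4-yne; 9 tert-butyl 2-diazopropanoate
Product: 11 (5R)-5-(2-bromoprop-2-en-1-yl)-3-methylfuran-2(5H)-one, via (aR)-allenoate 10 (not isolated)
Conditions: Cu(MeCN)4PF6 (5 mol %), C2-symmetric 2,6-bis(4-phenyl-4,5-dihydro-1,3-oxazol-2-yl)pyridine (6 mol %, its enantiomer chosen for (5R)-11), iPr2NEt (10 mol %), CH2Cl2, 0 °C, slow addition of 9; then TFA (20 mol %), AuCl3 (10 mol %), same flask, rt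
Reagents that add atoms: none
Why: Proposed new method: this is a single-flask merger without direct precedent as a tandem process; the closest known reaction types are the enantioselective copper-catalysed coupling of terminal alkynes with α-diazo esters to axially chiral 2,4-disubstituted allenoates and the gold-catalysed dealkylative cyclisation of tert-butyl allenoates to butenolides. The copper acetylide of 7 captures 9 as a copper carbene with loss of N2 (faster than the 1,2-hydride shift to tert-butyl acrylate), alkynyl migration to the carbene carbon forms the C3–C4 bond, and ligand-controlled protonation of the propargyl/allenyl copper species at the γ-carbon, favoured over α-protonation by the fully substituted α-carbon, should give (aR)-10. AuCl3 then binds the C4=C5 π-bond of the allene on the face anti to the ester, the ester carbonyl oxygen closes the only new ring by 5-endo-trig anti-oxyauration at C5 (O1–C5 bond), tert-butyl leaves as isobutene and the proton so released protodeaurates C4. The C5 stereocenter is therefore controlled first by the chiral copper ligand (axis) and then by stereospecific axis-to-centre transfer, the (aR)-allene giving (R)-C5 because the oxygen can only arrive from the ester side. The step needs acetylide capture over cyclopropanation (the 1,1-disubstituted alkene is deactivated by bromine), allenoate over 3-alkynoate formation, and cyclisation without loss of the axis, which the alkyl (non-benzylic) C5 substituent secures by disfavouring a planar zwitterion, while the merely catalytic hindered amine (neutralised by TFA before gold is added) should not isomerise 10 to a dienoate. In polarity terms C3 reacts as an electrophilic carbene and C4 as a nucleophilic acetylide, the reverse of their roles in an aldol or olefination approach.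

Step 6
Reactants: 11 (5R)-5-(2-bromoprop-2-en-1-yl)-3-methylfuran-2(5H)-one; 4 2-[(8-methoxy-2-oxo-2H-chromen-7-yl)oxy]acetaldehyde
Product: 12 7-{[2-hydroxy-3-methylidene-4-((2R)-4-methyl-5-oxo-2,5-dihydrofuran-2-yl)butyl]oxy}-8-methoxy-2H-chromen-2-one (both epimers at the carbinol carbon)
Conditions: CrCl2 (4 equiv), NiCl2 (2 mol %), degassed DMF, rt
Reagents that add atoms: none
Why: Nozaki–Hiyama–Kishi reaction, in which nickel-catalysed formation of the alkenylchromium species from the 2-bromoalkene is followed by chemoselective 1,2-addition to the aldehyde; both lactones are spared, the medium is non-basic so C5 is not epimerised, and the new carbinol centre is left uncontrolled because step 7 oxidises it.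

Step 7
Reactants: 12 7-{[2-hydroxy-3-methylidene-4-((2R)-4-methyl-5-oxo-2,5-dihydrofuran-2-yl)butyl]oxy}-8-methoxy-2H-chromen-2-one
Product: 13 7-{[3-methylidene-4-((2R)-4-methyl-5-oxo-2,5-dihydrofuran-2-yl)-2-oxobutyl]oxy}-8-methoxy-2H-chromen-2-one
Conditions: Dess–Martin periodinane (1.3 equiv), CH2Cl2, 0 °C to rt
Reagents that add atoms: none
Why: Dess–Martin oxidation of the secondary allylic alcohol to the α-methylene ketone under non-basic conditions that spare the butenolide γ-stereocenter and the coumarin; both carbinol epimers converge on the single target.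

## Compound list

1 | 7-hydroxy-8-methoxy-2H-chromen-2-one | Oc1ccc2ccc(=O)oc2c1OC | starting material
2 | 2-bromo-1,1-diethoxyethane | BrCC(OCC)OCC | starting material
3 | 7-(2,2-diethoxyethoxy)-8-methoxy-2H-chromen-2-one | CCOC(COc1ccc2ccc(=O)oc2c1OC)OCC | intermediate
4 | 2-[(8-methoxy-2-oxo-2H-chromen-7-yl)oxy]acetaldehyde | O=CCOc1ccc2ccc(=O)oc2c1OC | intermediate
5 | 2,3-dibromoprop-1-ene | C=C(Br)CBr | starting material
6 | ethynylmagnesium bromide | C#C[Mg]Br | starting material
7 | 2-bromopent-1-en-4-yne | C=C(Br)CC#C | intermediate
8 | L-alanine tert-butyl ester | C[C@H](N)C(=O)OC(C)(C)C | starting material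
9 | tert-butyl 2-diazopropanoate | CC(=[N+]=[N-])C(=O)OC(C)(C)C | intermediate
10 | tert-butyl (aR)-6-bromo-2-methylhepta-2,3,6-trienoate (not isolated) | CC(C(=O)OC(C)(C)C)=[C@@]=C([H])CC(Br)=C | intermediate
11 | (5R)-5-(2-bromoprop-2-en-1-yl)-3-methylfuran-2(5H)-one | C=C(Br)C[C@@H]1C=C(C)C(=O)O1 | intermediate
12 | 7-{[2-hydroxy-3-methylidene-4-((2R)-4-methyl-5-oxo-2,5-dihydrofuran-2-yl)butyl]oxy}-8-methoxy-2H-chromen-2-one, both carbinol epimers | C=C(C[C@@H]1C=C(C)C(=O)O1)C(O)COc1ccc2ccc(=O)oc2c1OC | intermediate
13 | 7-{[3-methylidene-4-((2R)-4-methyl-5-oxo-2,5-dihydrofuran-2-yl)-2-oxobutyl]oxy}-8-methoxy-2H-chromen-2-one | C=C(C[C@@H]1C=C(C)C(=O)O1)C(=O)COc1ccc2ccc(=O)oc2c1OC | target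

## Step count and risks

Total steps: 7. Longest linear sequence: 4 steps (steps 3, 5, 6, 7; the branches through steps 1–2 and through step 4 are no longer).

Steps most likely to fail:

Step 5 (key step, proposed new method). The enantioface control in the γ-protonation of the propargyl/allenyl copper species may be insufficient. α-Protonation may instead give the 3-alkynoate, which gold would turn into the β,γ-unsaturated enol lactone. The carbene may undergo 1,2-hydride shift, or the axis may erode during the gold stage. The fallback uses known chemistry and sets out from 5. Chromium-catalysed asymmetric 2-bromoallylation of acrolein with 5 (CrCl2 (10 mol %), chiral oxazoline–sulfonamide ligand, Mn, Cp2ZrCl2, THF) should give (R)-5-bromohexa-1,5-dien-3-ol F1. Acylation with methacryloyl chloride (Et3N, DMAP, CH2Cl2, 0 °C) should give (R)-5-bromohexa-1,5-dien-3-yl 2-methylprop-2-enoate F2. Ring-closing metathesis (second-generation Grubbs catalyst, toluene, 80 °C) should then close the butenolide with retention at the carbinol carbon and return to the route at 11.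

Step 6. Oxidative addition of the 2-bromoalkene may be sluggish, which would leave time for nickel-mediated ionisation of the allylic lactone C5–O bond (loss of configuration) and for decomposition of the aldehyde. The fallback moves the chromium-mediated union ahead of butenolide formation and sets out from 7 and 4. Their Nozaki–Hiyama–Kishi coupling (excess 7, CrCl2, NiCl2, DMF or DMSO, where forcing conditions are harmless because no lactone stereocenter is present) should give racemic 7-[(2-hydroxy-3-methylidenehex-5-yn-1-yl)oxy]-8-methoxy-2H-chromen-2-one F3. Silylation (TBSOTf, 2,6-lutidine, CH2Cl2) should give 7-{[2-(tert-butyldimethylsilyloxy)-3-methylidenehex-5-yn-1-yl]oxy}-8-methoxy-2H-chromen-2-one F4. The conditions of step 5 with 9 should then lead, through tert-butyl (aR)-7-(tert-butyldimethylsilyloxy)-8-[(8-methoxy-2-oxo-2H-chromen-7-yl)oxy]-2-methyl-6-methylideneocta-2,3-dienoate F5 (not isolated), to 7-{[2-(tert-butyldimethylsilyloxy)-3-methylidene-4-((2R)-4-methyl-5-oxo-2,5-dihydrofuran-2-yl)butyl]oxy}-8-methoxy-2H-chromen-2-one F6. Desilylation (HF·pyridine, THF, 0 °C) returns to the route at 12.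

Step 3. Double allylation through the acetylene bis-Grignard reagent, base-induced isomerisation of the skipped enyne to allene or conjugated enyne, and loss of the volatile product on isolation are possible. The fallback sets out from 5. Copper-catalysed coupling with ethynyltrimethylsilane under mild carbonate conditions (CuBr (10 mol %), K2CO3, Bu4NI, DMF, rt) should give the non-volatile, storable (4-bromopent-4-en-1-yn-1-yl)trimethylsilane F7. Desilylation (K2CO3, MeOH, rt) shortly before use returns to the route at 7.

## Further compounds

F1 | step 5 | (R)-5-bromohexa-1,5-dien-3-ol | C=C[C@H](O)CC(Br)=C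
F2 | step 5 | (R)-5-bromohexa-1,5-dien-3-yl 2-methylprop-2-enoate | C=C[C@H](OC(=O)C(C)=C)CC(Br)=C
F3 | step 6 | 7-[(2-hydroxy-3-methylidenehex-5-yn-1-yl)oxy]-8-methoxy-2H-chromen-2-one (racemic) | C#CCC(=C)C(O)COc1ccc2ccc(=O)oc2c1OC
F4 | step 6 | 7-{[2-(tert-butyldimethylsilyloxy)-3-methylidenehex-5-yn-1-yl]oxy}-8-methoxy-2H-chromen-2-one (racemic) | C#CCC(=C)C(O[Si](C)(C)C(C)(C)C)COc1ccc2ccc(=O)oc2c1OC
F5 | step 6 | tert-butyl (aR)-7-(tert-butyldimethylsilyloxy)-8-[(8-methoxy-2-oxo-2H-chromen-7-yl)oxy]-2-methyl-6-methylideneocta-2,3-dienoate (not isolated, both silyloxy epimers) | CC(C(=O)OC(C)(C)C)=[C@@]=C([H])CC(=C)C(O[Si](C)(C)C(C)(C)C)COc1ccc2ccc(=O)oc2c1OC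
F6 | step 6 | 7-{[2-(tert-butyldimethylsilyloxy)-3-methylidene-4-((2R)-4-methyl-5-oxo-2,5-dihydrofuran-2-yl)butyl]oxy}-8-methoxy-2H-chromen-2-one (both silyloxy epimers) | C=C(C[C@@H]1C=C(C)C(=O)O1)C(O[Si](C)(C)C(C)(C)C)COc1ccc2ccc(=O)oc2c1OC
F7 | step 3 | (4-bromopent-4-en-1-yn-1-yl)trimethylsilane | C=C(Br)CC#C[Si](C)(C)C
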